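**Retrosynthetic overview**

1. Upper flavan unit = rings A, C, B; lower unit = rings D, F, E; each unit has its own flavan numbering. The target comes from global hydrogenolysis of a benzyl-protected dimer whose lower C3–OH arises from a C3 formyl group by Baeyer–Villiger oxidation with retention.
2. Key disconnection: the C2–C3 bond of pyran ring F. It is closed on a ring D cinnamaldehyde by a redox-neutral cascade: 1,5-hydride shift from the benzylic C2–H of the O1 benzyl ether to C4, then attack of enamine carbon C3 on oxocarbenium carbon C2. This sets C2 and C3 and leaves C4 as the CH2 of the target.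
3. Enabling feature: C2 carries O1 and ring E, whose 4-oxygen and O1 stabilise the cation left by hydride loss, and C2–H sits 1,5 to C4 because O1 and the C4 side chain are ortho on ring D.
4. The cinnamaldehyde comes from 5,7-dihydroxycoumarin (ring D plus a masked C4–C3–CHO chain). Its lactone oxygen (the future O5) is tied back, so the flavan-4-yl cation enters at coumarin C8, which is C6 of ring D; this fixes the 4→6 link. The coumarin 5-OH becomes O1.
5. Ring order: rings A, B, C are bought with (2R,3R)-fustin; ring D arrives with the coumarin (interflavanyl bond by Friedel–Crafts, C4 trans to the 3-OH); ring E is attached as a benzyl ether on O1; ring F is closed last.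

Key step: step 9

Assumption: (2R,3R)-fustin is bought as the single enantiomer and supplies C2 and C3 of the upper unit.

**Step 1**
Reactants: 1 (2R,3R)-fustin
Product: 2 7,3',4'-tri-O-benzylfustin
Conditions: BnBr (3.3 equiv), K2CO3, DMF, 25 °C
Reagents that add atoms: benzyl bromide, BrCc1ccccc1
Why: Williamson ether synthesis: K2CO3 ionises only the three phenols, so the C3 alcohol stays free, and once the 4'-oxygen is capped the quinone-methide opening of ring C that would epimerise C2 is blocked, so both stereocentres of 1 are kept.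

**Step 2**
Reactants: 2 7,3',4'-tri-O-benzylfustin
Product: 3 tri-O-benzyl flavan-3,4-diol (2R,3S,4R)
Conditions: NaBH4, THF/MeOH (1:1), 0 °C
Reagents that add atoms: none
Why: Borohydride reduction of the aryl ketone, which for 2,3-trans dihydroflavonols is expected to favour the 3,4-trans diol (4R); the C4 configuration is immaterial because C4 is ionised in step 3.

**Step 3**
Reactants: 3 tri-O-benzyl flavan-3,4-diol; 4 5,7-dihydroxycoumarin (4 equiv)
Product: 5 8-(flavan-4-yl)-5,7-dihydroxycoumarin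
Conditions: BF3·OEt2 (0.5 equiv), 1,4-dioxane, 15 → 25 °C
Reagents that add atoms: none
Why: Friedel–Crafts alkylation through the C4 benzylic cation formed by loss of water from 3 (stabilised by the 7-benzyloxy group para to C4a): the coumarin is expected to react at C8, which is ortho to the 7-OH, para to the 5-OH and flanked by the ring-bound lactone oxygen, and to approach the half-chair cation anti to the C3 hydroxyl, so that C4 is set as S (3,4-trans) from either C4 epimer of 3.

**Step 4**
Reactants: 6 3,4,5-tris(benzyloxy)benzyl alcohol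
Product: 7 3,4,5-tris(benzyloxy)benzyl bromide
Conditions: PBr3 (0.4 equiv), CH2Cl2, 0 °C
Reagents that add atoms: phosphorus tribromide, BrP(Br)Br
Why: Conversion of the benzylic alcohol into the bromide with PBr3 (substitution of the intermediate phosphite by bromide), routine for an electron-rich benzyl alcohol; no stereocentre is involved.

**Step 5**
Reactants: 5 8-(flavan-4-yl)-5,7-dihydroxycoumarin; 7 3,4,5-tris(benzyloxy)benzyl bromide (2.3 equiv)
Product: 8 5,7-bis-O-[3,4,5-tris(benzyloxy)benzyl] coumarin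
Conditions: K2CO3, n-Bu4NI (cat.), DMF, 40 °C
Reagents that add atoms: none
Why: Williamson ether synthesis on both coumarin phenols with the same bromide, so the two hydroxyls need not be told apart (the O7 ether is a spectator that leaves in step 11); the secondary C3 alcohol is not ionised by K2CO3 and the lactone is stable to anhydrous carbonate.

**Step 6**
Reactants: 8 5,7-bis-O-[3,4,5-tris(benzyloxy)benzyl] coumarin
Product: 9 ring-opened phenol with (Z)-3-hydroxyprop-1-enyl side chain
Conditions: i-Bu2AlH (5 equiv), CH2Cl2, −78 → 0 °C; aqueous potassium sodium tartrate (KNaC4H4O6) work-up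
Reagents that add atoms: none
Why: i-Bu2AlH reduces the conjugated lactone by 1,2-hydride addition through the lactol to the ring-opened allylic alcohol and phenol, the Z double bond being inherited from the coumarin ring; benzyl ethers are inert and no stereocentre is formed.

**Step 7**
Reactants: 9 ring-opened phenol
Product: 10 O5-[4-(trifluoromethyl)benzyl] ether of 9
Conditions: 4-(trifluoromethyl)benzyl bromide (1.1 equiv), K2CO3, DMF, 25 °C
Reagents that add atoms: 4-(trifluoromethyl)benzyl bromide, BrCc1ccc(cc1)C(F)(F)F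
Why: Williamson ether synthesis selective for the only phenol (the two alcohols are not ionised by K2CO3); the 4-(trifluoromethyl)benzyl group is chosen because its electron-poor benzylic C–H is a poor hydride donor in step 9 yet still falls to hydrogenolysis in step 11.

**Step 8**
Reactants: 10 allylic alcohol
Product: 11 (Z)-cinnamaldehyde of ring D
Conditions: MnO2 (activated, 20 equiv), CH2Cl2, 25 °C
Reagents that add atoms: none
Why: Chemoselective MnO2 oxidation of the allylic alcohol to the enal, which leaves the non-activated secondary C3 alcohol untouched; partial Z to E isomerisation is harmless because both isomers converge in step 9.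

**Step 9**
Reactants: 11 (Z)-cinnamaldehyde of ring D
Product: 14 trans-3-formylflavan (lower unit 2S,3S), via iminium ion 12 (not isolated), via oxocarbenium enamine 13 (not isolated)
Conditions: (R)-2-{bis[3,5-bis(trifluoromethyl)phenyl][(trimethylsilyl)oxy]methyl}pyrrolidine (20 mol%), CF3CO2H (20 mol%), ClCH2CH2Cl, 60 °C
Reagents that add atoms: none
Why: Proposed new method: condensation of 11 with the amine gives iminium ion 12, whose C4 (the beta-carbon, on ring D) should accept the benzylic C2–H of the neighbouring O1 ether by a 1,5-hydride shift through a six-membered transition state, giving 13, in which C4 is already the CH2 of the target, C3 is an enamine carbon and C2 is an oxocarbenium carbon; C3 then bonds to C2 and hydrolysis by the water formed at the start returns the catalyst. The closest known reaction type is the redox-neutral 1,5-hydride-transfer/cyclisation cascade, known with Lewis acids for benzyl aryl ethers and alkylidene malonates (giving chromans) and with chiral secondary amines for o-(dialkylamino)cinnamaldehydes and cyclic ether donors; new here is the pairing of a benzyl aryl ether donor with iminium activation. Ring F closes by C2–C3 bond formation, the exocyclic enamine carbon attacking the endocyclic oxocarbenium carbon (6-enolexo-endo-trig, half-chair). The catalyst sets C3: by the usual shielding model for this catalyst class (the S catalyst directs electrophiles to the Si face of the E-enamine), the R catalyst should make C3 bond through its Re face, and the half-chair with ring E pseudo-equatorial then fixes C2 trans to the formyl group. The trans arrangement is also the thermodynamic one, since the formyl-bearing carbon can equilibrate through the enamine, and the E and Z isomers of 11 converge through 12. The step needs site selectivity among benzylic C–H bonds, secured because only the O1 benzyl group is both ortho to the enal (1,5 relation) and electron-rich (4-oxygen of ring E plus O1), whereas the other ortho ether carries the electron-poor 4-(trifluoromethyl)benzyl group and the O7 ether is para and out of reach.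

**Step 10**
Reactants: 14 trans-3-formylflavan
Product: 16 benzyl-protected derivative of the target, via formate 15 (not isolated)
Conditions: mCPBA (1.5 equiv), CH2Cl2, 0 → 25 °C; aqueous Na2S2O3/NaHCO3 wash; then K2CO3 (0.2 equiv), MeOH, 0 °C
Reagents that add atoms: meta-chloroperoxybenzoic acid, OOC(=O)c1cccc(Cl)c1
Why: Baeyer–Villiger oxidation of the alpha-branched aldehyde, in which the secondary carbon C3 should migrate to oxygen with retention in preference to hydride, followed by transesterification of the formate with methanol, so that the C3 configuration set in step 9 is carried into the alcohol (3S) and C2 becomes 2R by priority change only.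

**Step 11**
Reactants: 16 benzyl-protected derivative of the target
Product: 17 target
Conditions: H2 (1 atm), Pd(OH)2/C, THF/MeOH (1:1, degassed), 25 °C
Reagents that add atoms: none
Why: Hydrogenolysis over Pd(OH)2/C should cleave the eleven benzyl-type ArO–CH2Ar bonds (nine benzyl, one tris(benzyloxy)benzyl and one 4-(trifluoromethyl)benzyl ether) under neutral conditions, while the cyclic benzylic C2–O1 ethers of both pyran rings and all five stereocentres are left untouched.

**Compound list**

Abbreviations used in names: Fis = (2R,3S,4S)-7-(benzyloxy)-2-[3,4-bis(benzyloxy)phenyl]-3-hydroxychroman-4-yl (upper unit, bonded through C4); TBB = 3,4,5-tris(benzyloxy)benzyl; TFB = 4-(trifluoromethyl)benzyl; Cat = the (R)-pyrrolidine catalyst of step 9, bonded through nitrogen.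

1 | (2R,3R)-fustin, (2R,3R)-2-(3,4-dihydroxyphenyl)-3,7-dihydroxychroman-4-one | Oc1ccc2c(c1)O[C@H](c1ccc(O)c(O)c1)[C@@H](O)C2=O | starting material
2 | (2R,3R)-7-(benzyloxy)-2-[3,4-bis(benzyloxy)phenyl]-3-hydroxychroman-4-one | c1ccccc1COc1ccc2c(c1)O[C@H](c1ccc(OCc3ccccc3)c(OCc3ccccc3)c1)[C@@H](O)C2=O | intermediate
3 | (2R,3S,4R)-7-(benzyloxy)-2-[3,4-bis(benzyloxy)phenyl]chromane-3,4-diol (any 4S epimer is carried along) | c1ccccc1COc1ccc2c(c1)O[C@H](c1ccc(OCc3ccccc3)c(OCc3ccccc3)c1)[C@@H](O)[C@@H]2O | intermediate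
4 | 5,7-dihydroxy-2H-chromen-2-one (5,7-dihydroxycoumarin) | O=c1ccc2c(O)cc(O)cc2o1 | starting material
5 | 8-Fis-5,7-dihydroxy-2H-chromen-2-one | c1ccccc1COc1ccc2c(c1)O[C@H](c1ccc(OCc3ccccc3)c(OCc3ccccc3)c1)[C@@H](O)[C@@H]2c1c(O)cc(O)c2ccc(=O)oc12 | intermediate
6 | [3,4,5-tris(benzyloxy)phenyl]methanol | OCc1cc(OCc2ccccc2)c(OCc2ccccc2)c(OCc2ccccc2)c1 | starting material
7 | 1,2,3-tris(benzyloxy)-5-(bromomethyl)benzene (TBB bromide) | BrCc1cc(OCc2ccccc2)c(OCc2ccccc2)c(OCc2ccccc2)c1 | intermediate
8 | 8-Fis-5,7-bis(TBB-oxy)-2H-chromen-2-one | c1ccccc1COc1ccc2c(c1)O[C@H](c1ccc(OCc3ccccc3)c(OCc3ccccc3)c1)[C@@H](O)[C@@H]2c1c(OCc3cc(OCc4ccccc4)c(OCc4ccccc4)c(OCc4ccccc4)c3)cc(OCc3cc(OCc4ccccc4)c(OCc4ccccc4)c(OCc4ccccc4)c3)c2ccc(=O)oc12 | intermediate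
9 | 2-Fis-6-[(1Z)-3-hydroxyprop-1-en-1-yl]-3,5-bis(TBB-oxy)phenol | c1ccccc1COc1ccc2c(c1)O[C@H](c1ccc(OCc3ccccc3)c(OCc3ccccc3)c1)[C@@H](O)[C@@H]2c1c(OCc3cc(OCc4ccccc4)c(OCc4ccccc4)c(OCc4ccccc4)c3)cc(OCc3cc(OCc4ccccc4)c(OCc4ccccc4)c(OCc4ccccc4)c3)c(/C=C\CO)c1O | intermediate
10 | (2Z)-3-[3-Fis-2-(TFB-oxy)-4,6-bis(TBB-oxy)phenyl]prop-2-en-1-ol | c1ccccc1COc1ccc2c(c1)O[C@H](c1ccc(OCc3ccccc3)c(OCc3ccccc3)c1)[C@@H](O)[C@@H]2c1c(OCc3cc(OCc4ccccc4)c(OCc4ccccc4)c(OCc4ccccc4)c3)cc(OCc3cc(OCc4ccccc4)c(OCc4ccccc4)c(OCc4ccccc4)c3)c(/C=C\CO)c1OCc1ccc(cc1)C(F)(F)F | intermediate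
11 | (2Z)-3-[3-Fis-2-(TFB-oxy)-4,6-bis(TBB-oxy)phenyl]prop-2-enal | c1ccccc1COc1ccc2c(c1)O[C@H](c1ccc(OCc3ccccc3)c(OCc3ccccc3)c1)[C@@H](O)[C@@H]2c1c(OCc3cc(OCc4ccccc4)c(OCc4ccccc4)c(OCc4ccccc4)c3)cc(OCc3cc(OCc4ccccc4)c(OCc4ccccc4)c(OCc4ccccc4)c3)c(/C=C\C=O)c1OCc1ccc(cc1)C(F)(F)F | intermediate
12 | iminium trifluoroacetate of 11 and Cat: the ring D side chain is (E)-CH=CH–CH=N+(Cat) | c1ccccc1COc1ccc2c(c1)O[C@H](c1ccc(OCc3ccccc3)c(OCc3ccccc3)c1)[C@@H](O)[C@@H]2c1c(OCc3cc(OCc4ccccc4)c(OCc4ccccc4)c(OCc4ccccc4)c3)cc(OCc3cc(OCc4ccccc4)c(OCc4ccccc4)c(OCc4ccccc4)c3)c(/C=C/C=[N+]5\CCC[C@@H]5C(O[Si](C)(C)C)(c5cc(cc(c5)C(F)(F)F)C(F)(F)F)c5cc(cc(c5)C(F)(F)F)C(F)(F)F)c1OCc1ccc(cc1)C(F)(F)F.[O-]C(=O)C(F)(F)F | intermediate (not isolated)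
13 | oxocarbenium enamine trifluoroacetate: the side chain is CH2–CH=CH–N(Cat) (E) and O1 is ArO+=CH–[3,4,5-tris(benzyloxy)phenyl] | c1ccccc1COc1ccc2c(c1)O[C@H](c1ccc(OCc3ccccc3)c(OCc3ccccc3)c1)[C@@H](O)[C@@H]2c1c(OCc3cc(OCc4ccccc4)c(OCc4ccccc4)c(OCc4ccccc4)c3)cc([O+]=Cc3cc(OCc4ccccc4)c(OCc4ccccc4)c(OCc4ccccc4)c3)c(C/C=C/N5CCC[C@@H]5C(O[Si](C)(C)C)(c5cc(cc(c5)C(F)(F)F)C(F)(F)F)c5cc(cc(c5)C(F)(F)F)C(F)(F)F)c1OCc1ccc(cc1)C(F)(F)F.[O-]C(=O)C(F)(F)F | intermediate (not isolated)
14 | (2S,3S)-6-Fis-2-[3,4,5-tris(benzyloxy)phenyl]-5-(TFB-oxy)-7-(TBB-oxy)chromane-3-carbaldehyde (2,3-trans) | c1ccccc1COc1ccc2c(c1)O[C@H](c1ccc(OCc3ccccc3)c(OCc3ccccc3)c1)[C@@H](O)[C@@H]2c1c(OCc3cc(OCc4ccccc4)c(OCc4ccccc4)c(OCc4ccccc4)c3)cc2c(c1OCc1ccc(cc1)C(F)(F)F)C[C@H](C=O)[C@@H](c1cc(OCc3ccccc3)c(OCc3ccccc3)c(OCc3ccccc3)c1)O2 | intermediate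
15 | (2R,3S)-6-Fis-2-[3,4,5-tris(benzyloxy)phenyl]-5-(TFB-oxy)-7-(TBB-oxy)chroman-3-yl formate | c1ccccc1COc1ccc2c(c1)O[C@H](c1ccc(OCc3ccccc3)c(OCc3ccccc3)c1)[C@@H](O)[C@@H]2c1c(OCc3cc(OCc4ccccc4)c(OCc4ccccc4)c(OCc4ccccc4)c3)cc2c(c1OCc1ccc(cc1)C(F)(F)F)C[C@H](OC=O)[C@@H](c1cc(OCc3ccccc3)c(OCc3ccccc3)c(OCc3ccccc3)c1)O2 | intermediate (not isolated)
16 | (2R,3S)-6-Fis-2-[3,4,5-tris(benzyloxy)phenyl]-5-(TFB-oxy)-7-(TBB-oxy)chroman-3-ol | c1ccccc1COc1ccc2c(c1)O[C@H](c1ccc(OCc3ccccc3)c(OCc3ccccc3)c1)[C@@H](O)[C@@H]2c1c(OCc3cc(OCc4ccccc4)c(OCc4ccccc4)c(OCc4ccccc4)c3)cc2c(c1OCc1ccc(cc1)C(F)(F)F)C[C@H](O)[C@@H](c1cc(OCc3ccccc3)c(OCc3ccccc3)c(OCc3ccccc3)c1)O2 | intermediate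
17 | target | Oc1ccc2c(c1)O[C@H](c1ccc(O)c(O)c1)[C@@H](O)[C@@H]2c1c(O)cc2c(c1O)C[C@H](O)[C@@H](c1cc(O)c(O)c(O)c1)O2 | target

**Totals**

Total step count: 11. Longest linear sequence: 10 steps (1 to 17 through steps 1–3 and 5–11; step 4 is a one-step side branch).

**Steps most likely to fail, with fallbacks**

1. Step 9 (proposed method). Hydride transfer from the benzyl aryl ether to the iminium ion may be too slow, so that hydrolysis of the oxocarbenium ion (loss of ring E as its aldehyde), desilylation of the catalyst or acid cleavage of the TBB ethers outruns ring closure; the catalyst may also control the enamine face incompletely. The fallback sets out from 11 and uses the known Lewis-acid mode of the same internal redox reaction: BF3·OEt2 in CH2Cl2 (0 → 25 °C), where the hydride goes to the boron-bound enal and the boron enolate closes ring F. Without a chiral controller this should give 14 together with the (2R,3R)-trans aldehyde F1. The two are diastereomers because the upper unit is chiral, and they are separated by chromatography. The route is rejoined at 14.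

2. Step 3. The Friedel–Crafts reaction may show poor site selectivity (attack through C6 or C3 of the coumarin, double alkylation, self-condensation of the cation with ring A of 3) and incomplete facial selectivity at C4 of the 5-deoxy flavanyl cation. The fallback changes the order of events so that the nucleophile is the bulkier, fully etherified coumarin. Compound 4 is alkylated with 7 (K2CO3, DMF) to 5,7-bis(TBB-oxy)coumarin F2, and 3 is then coupled with F2 (BF3·OEt2, CH2Cl2, −40 °C). C6 of F2 is flanked by two large ethers, so only C8 is open, and the bulk and low temperature should favour attack anti to the C3 hydroxyl. The product is 8, where the route is rejoined; 5 and step 5 are bypassed.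

3. Step 10. Hydride may migrate in competition with C3 in the peracid adduct, giving the carboxylic acid, or the formyl-bearing carbon may epimerise before oxidation. The fallback sets out from 14: homologation of the aldehyde with diazomethane (Et2O/MeOH, 0 °C) gives methyl ketone F3, whose Baeyer–Villiger oxidation (mCPBA, CH2Cl2) proceeds by migration of the secondary carbon over methyl with retention to give acetate F4. K2CO3 in MeOH then gives 16, where the route is rejoined.

**Further compounds**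

F1 | step 9 | (2R,3R)-6-Fis-2-[3,4,5-tris(benzyloxy)phenyl]-5-(TFB-oxy)-7-(TBB-oxy)chromane-3-carbaldehyde | c1ccccc1COc1ccc2c(c1)O[C@H](c1ccc(OCc3ccccc3)c(OCc3ccccc3)c1)[C@@H](O)[C@@H]2c1c(OCc3cc(OCc4ccccc4)c(OCc4ccccc4)c(OCc4ccccc4)c3)cc2c(c1OCc1ccc(cc1)C(F)(F)F)C[C@@H](C=O)[C@H](c1cc(OCc3ccccc3)c(OCc3ccccc3)c(OCc3ccccc3)c1)O2
F2 | step 3 | 5,7-bis(TBB-oxy)-2H-chromen-2-one | O=c1ccc2c(OCc3cc(OCc4ccccc4)c(OCc4ccccc4)c(OCc4ccccc4)c3)cc(OCc3cc(OCc4ccccc4)c(OCc4ccccc4)c(OCc4ccccc4)c3)cc2o1
F3 | step 10 | 1-[(2S,3S)-6-Fis-2-[3,4,5-tris(benzyloxy)phenyl]-5-(TFB-oxy)-7-(TBB-oxy)chroman-3-yl]ethanone | c1ccccc1COc1ccc2c(c1)O[C@H](c1ccc(OCc3ccccc3)c(OCc3ccccc3)c1)[C@@H](O)[C@@H]2c1c(OCc3cc(OCc4ccccc4)c(OCc4ccccc4)c(OCc4ccccc4)c3)cc2c(c1OCc1ccc(cc1)C(F)(F)F)C[C@H](C(C)=O)[C@@H](c1cc(OCc3ccccc3)c(OCc3ccccc3)c(OCc3ccccc3)c1)O2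
F4 | step 10 | (2R,3S)-6-Fis-2-[3,4,5-tris(benzyloxy)phenyl]-5-(TFB-oxy)-7-(TBB-oxy)chroman-3-yl acetate | c1ccccc1COc1ccc2c(c1)O[C@H](c1ccc(OCc3ccccc3)c(OCc3ccccc3)c1)[C@@H](O)[C@@H]2c1c(OCc3cc(OCc4ccccc4)c(OCc4ccccc4)c(OCc4ccccc4)c3)cc2c(c1OCc1ccc(cc1)C(F)(F)F)C[C@H](OC(C)=O)[C@@H](c1cc(OCc3ccccc3)c(OCc3ccccc3)c(OCc3ccccc3)c1)O2
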